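Ring B is cut from ring A at two bonds, C4–C4a and C1–C8a. One palladium/norbornene relay makes both: an aryl iodide is alkylated at its free ortho C–H by a chiral iodoalkene, and the returning arylpalladium closes ring B by a Heck reaction that leaves C1 as an exocyclic methylene, a masked ketone. The step exploits the ortho-fusion of ring B at C4a and C8a next to the C8 oxygen: with iodine on C8a and methoxy on C8, only C4a–H can be metalated. The precursors are 4-iodo-3-methoxybiphenyl and an (R)-silyloxy iodopentene from (R)-epichlorohydrin; the pyranone is joined to C5 afterwards by Suzuki coupling.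

Key step: step 6

Remark: atoms are numbered as in 1-tetralone (C1 carbonyl, C3 carbinol, C4a/C8a ring fusion, C5 pyranone, C6 phenyl, C8 phenol); ring A is the benzene ring, ring B the ketone ring; the target SMILES is read as the (3S) enantiomer.

Step 1
Reactants: 1 4-bromo-2-methoxyaniline; 2 phenylboronic acid
Product: 3 3-methoxybiphenyl-4-amine
Conditions: Pd(PPh3)4 (3 mol%), K2CO3 (2.5 equiv), 1,4-dioxane/H2O (4:1), 90 °C
Reagents that add atoms: none
Why: Suzuki–Miyaura coupling of an aryl bromide with phenylboronic acid is routine and tolerates the free amino group.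

Step 2
Reactants: 3 3-methoxybiphenyl-4-amine
Product: 5 4-iodo-3-methoxybiphenyl, via diazonium chloride 4 (not isolated)
Conditions: NaNO2 (1.1 equiv), aq. HCl, MeCN, 0 °C; then KI (2 equiv), H2O, 0 °C → rt
Reagents that add atoms: potassium iodide, [K+].[I-]
Why: Diazotisation followed by iodide displacement (Sandmeyer-type iodination, no copper needed) replaces the amino group at the same carbon, so iodine ends ortho to methoxy and para to phenyl.

Step 3
Reactants: 6 (R)-epichlorohydrin; 7 vinylmagnesium bromide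
Product: 8 (2R)-1-chloropent-4-en-2-ol
Conditions: CuI (10 mol%), THF, −40 → −20 °C; then aq. NH4Cl
Reagents that add atoms: none
Why: Copper-catalysed Grignard opening of the epoxide occurs by SN2 attack at the unsubstituted terminus, so the stereocentre of 6 is untouched and becomes the (R)-carbinol of 8, while the chloride survives at low temperature.

Step 4
Reactants: 8 (2R)-1-chloropent-4-en-2-ol
Product: 9 tert-butyl{[(2R)-1-chloropent-4-en-2-yl]oxy}dimethylsilane
Conditions: TBSCl (1.2 equiv), imidazole (2.5 equiv), DMF, rt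
Reagents that add atoms: tert-butyldimethylsilyl chloride, CC(C)(C)[Si](C)(C)Cl
Why: Silylation of a secondary alcohol with imidazole as base is standard, and imidazole is too weak a base to close the chlorohydrin to an epoxide.

Step 5
Reactants: 9 tert-butyl{[(2R)-1-chloropent-4-en-2-yl]oxy}dimethylsilane
Product: 10 tert-butyl{[(2R)-1-iodopent-4-en-2-yl]oxy}dimethylsilane
Conditions: NaI (5 equiv), butan-2-one, 80 °C, dark
Reagents that add atoms: sodium iodide, [Na+].[I-]
Why: Finkelstein halide exchange (SN2 at the primary carbon, driven by precipitation of NaCl) gives the more reactive iodide without touching the stereocentre.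

Step 6
Reactants: 5 4-iodo-3-methoxybiphenyl; 10 tert-butyl{[(2R)-1-iodopent-4-en-2-yl]oxy}dimethylsilane
Product: 11 (3R)-3-(tert-butyldimethylsilyloxy)-8-methoxy-1-methylidene-6-phenyl-1,2,3,4-tetrahydronaphthalene
Conditions: Pd(OAc)2 (10 mol%), tri(2-furyl)phosphine (20 mol%), norbornene (2 equiv), Cs2CO3 (3 equiv), 10 (1.3 equiv), MeCN, 85 °C, sealed tube
Reagents that add atoms: none
Why: Zerovalent palladium inserts into the C8a–I bond of 5, norbornene inserts into the aryl–palladium bond, and the resulting alkylpalladium metalates the only free ortho position, C4a–H, to give a five-membered palladacycle. The primary C–I bond of 10 adds to this palladacycle to give tetravalent palladium and reductive elimination forms C4–C4a; with both ortho positions now substituted, norbornene is expelled by β-carbon elimination. The arylpalladium regenerated at C8a closes ring B by 6-exo-trig carbopalladation of the terminal alkene (C1–C8a), and β-hydride elimination of the single β-hydrogen at C1 leaves the exocyclic methylene while Cs2CO3 returns zerovalent palladium. The closest known reaction type is the Catellani ortho-alkylation of ortho-substituted aryl iodides with haloalkyl alkenes terminated by an intramolecular Heck reaction. No stereocentre is created: C3 is not a reacting carbon and keeps the arrangement of 10 (the descriptor reads R here only because C1 is not yet a carbonyl). Site selectivity for C4a is secured by the C8 methoxy group, which also delays norbornene loss until after alkylation, and the five-atom tether favours 6-exo over 7-endo closure.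

Step 7
Reactants: 11 (3R)-3-(tert-butyldimethylsilyloxy)-8-methoxy-1-methylidene-6-phenyl-1,2,3,4-tetrahydronaphthalene
Product: 13 (3S)-3-(tert-butyldimethylsilyloxy)-8-methoxy-6-phenyl-3,4-dihydronaphthalen-1(2H)-one, via spiro ozonide 12 (not isolated)
Conditions: O3, CH2Cl2, −78 °C (stopped at first persistent blue); then Me2S (5 equiv), −78 °C → rt
Reagents that add atoms: ozone, [O-][O+]=O
Why: Ozonolysis of the electron-rich 1,1-disubstituted styrene-type alkene is far faster than attack on the arenes, and reductive work-up of the ozonide gives the C1 ketone with loss of the methylene carbon as formaldehyde.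

Step 8
Reactants: 13 (3S)-3-(tert-butyldimethylsilyloxy)-8-methoxy-6-phenyl-3,4-dihydronaphthalen-1(2H)-one
Product: 14 (3S)-5-bromo-3-(tert-butyldimethylsilyloxy)-8-methoxy-6-phenyl-3,4-dihydronaphthalen-1(2H)-one
Conditions: NBS (1.05 equiv), MeCN, 0 °C → rt, dark
Reagents that add atoms: N-bromosuccinimide, O=C1CCC(=O)N1Br
Why: Electrophilic aromatic bromination with NBS in acetonitrile goes para to the methoxy group, and C5 is further activated by the adjacent alkyl-bearing C4a, whereas C7 is only ortho to methoxy and the pendant phenyl ring is not activated.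

Step 9
Reactants: 14 (3S)-5-bromo-3-(tert-butyldimethylsilyloxy)-8-methoxy-6-phenyl-3,4-dihydronaphthalen-1(2H)-one
Product: 15 (3S)-3-(tert-butyldimethylsilyloxy)-8-methoxy-6-phenyl-5-(4,4,5,5-tetramethyl-1,3,2-dioxaborolan-2-yl)-3,4-dihydronaphthalen-1(2H)-one
Conditions: B2pin2 (1.5 equiv), Pd2(dba)3 (2.5 mol%), XPhos (10 mol%), KOAc (3 equiv), 1,4-dioxane, 90 °C
Reagents that add atoms: bis(pinacolato)diboron, CC1(C)OB(OC1(C)C)B1OC(C)(C)C(C)(C)O1
Why: Miyaura borylation with a bulky biarylphosphine copes with the doubly ortho-flanked bromide, and KOAc is too weak a base to enolise the β-silyloxy ketone appreciably.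

Step 10
Reactants: 16 malonyl dichloride (two molecules per molecule of product)
Product: 19 6-chloro-4-hydroxy-2H-pyran-2-one, via pyranone acyl chloride 17 (not isolated), via pyranone carboxylic acid 18 (not isolated)
Conditions: neat 16, rt, 5 d, moisture excluded; then H2O (1 equiv per 17), 1,4-dioxane, rt; then 90 °C
Reagents that add atoms: malonyl dichloride (second molecule of 16), O=C(Cl)CC(=O)Cl; water, O
Why: Two molecules of 16 join by C-acylation and enol lactonisation with loss of two HCl (the chloro analogue of dehydroacetic acid formation) to give 17, whose acyl chloride is hydrolysed by water faster than the C6 chloride of the ring, and the resulting β-keto-type acid 18 loses CO2 on warming, so that the water oxygen is carried only as far as 18 while all heavy atoms of 19 come from the two malonyl units.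

Step 11
Reactants: 19 6-chloro-4-hydroxy-2H-pyran-2-one
Product: 20 4-(benzyloxy)-6-chloro-2H-pyran-2-one
Conditions: BnOH (1.1 equiv), PPh3 (1.2 equiv), DIAD (1.2 equiv), THF, 0 °C → rt
Reagents that add atoms: benzyl alcohol, OCc1ccccc1
Why: Mitsunobu alkylation of the acidic vinylogous acid takes place on the C4 oxygen under neutral conditions that spare the C6 chloride, and benzyl is chosen because it can later be removed without base.

Step 12
Reactants: 15 (3S)-3-(tert-butyldimethylsilyloxy)-8-methoxy-6-phenyl-5-(4,4,5,5-tetramethyl-1,3,2-dioxaborolan-2-yl)-3,4-dihydronaphthalen-1(2H)-one; 20 4-(benzyloxy)-6-chloro-2H-pyran-2-one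
Product: 21 (3S)-5-[4-(benzyloxy)-2-oxo-2H-pyran-6-yl]-3-(tert-butyldimethylsilyloxy)-8-methoxy-6-phenyl-3,4-dihydronaphthalen-1(2H)-one
Conditions: Pd(OAc)2 (5 mol%), SPhos (10 mol%), K3PO4 (3 equiv), 20 (1.3 equiv), degassed toluene/H2O (10:1), 60 °C
Reagents that add atoms: none
Why: In this Suzuki–Miyaura coupling the C6–Cl bond of the pyranone behaves as a vinylogous acyl chloride that adds readily to zerovalent palladium, and SPhos promotes transmetalation of the hindered boronate at a temperature and basicity low enough to spare the β-silyloxy ketone.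

Step 13
Reactants: 21 (3S)-5-[4-(benzyloxy)-2-oxo-2H-pyran-6-yl]-3-(tert-butyldimethylsilyloxy)-8-methoxy-6-phenyl-3,4-dihydronaphthalen-1(2H)-one
Product: 22 (3S)-3-(tert-butyldimethylsilyloxy)-8-hydroxy-5-(4-hydroxy-2-oxo-2H-pyran-6-yl)-6-phenyl-3,4-dihydronaphthalen-1(2H)-one
Conditions: BCl3 (1 M in CH2Cl2, 5 equiv), pentamethylbenzene (5 equiv), CH2Cl2, −78 → 0 °C; then H2O
Reagents that add atoms: none
Why: BCl3 chelated between the C1 carbonyl and the peri C8 oxygen removes that methyl group selectively (chelation-assisted ether cleavage) and also ionises the benzyl vinylogous ester, the benzyl cation being trapped by pentamethylbenzene, while the secondary silyl ether is expected to survive at low temperature.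

Step 14
Reactants: 22 (3S)-3-(tert-butyldimethylsilyloxy)-8-hydroxy-5-(4-hydroxy-2-oxo-2H-pyran-6-yl)-6-phenyl-3,4-dihydronaphthalen-1(2H)-one
Product: 23 wailupemycin F, (3S)-3,8-dihydroxy-5-(4-hydroxy-2-oxo-2H-pyran-6-yl)-6-phenyl-3,4-dihydronaphthalen-1(2H)-one
Conditions: HF·pyridine, pyridine, THF, 0 °C → rt; work-up at pH 5–6
Reagents that add atoms: none
Why: Fluoride-mediated desilylation under buffered, non-basic conditions frees the C3 alcohol without inviting E1cB dehydration of the β-hydroxy ketone, and the stereocentre is not involved.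

Compound list

1 | 4-bromo-2-methoxyaniline | Nc1ccc(Br)cc1OC | starting material
2 | phenylboronic acid | OB(O)c1ccccc1 | starting material
3 | 3-methoxybiphenyl-4-amine (2-methoxy-4-phenylaniline) | COc1cc(-c2ccccc2)ccc1N | intermediate
4 | 3-methoxybiphenyl-4-diazonium chloride (formed and consumed in step 2) | COc1cc(-c2ccccc2)ccc1[N+]#N.[Cl-] | intermediate
5 | 4-iodo-3-methoxybiphenyl | COc1cc(-c2ccccc2)ccc1I | intermediate
6 | (R)-epichlorohydrin, (2R)-2-(chloromethyl)oxirane | ClC[C@H]1CO1 | starting material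
7 | vinylmagnesium bromide | C=C[Mg]Br | starting material
8 | (2R)-1-chloropent-4-en-2-ol | C=CC[C@@H](O)CCl | intermediate
9 | tert-butyl{[(2R)-1-chloropent-4-en-2-yl]oxy}dimethylsilane | C=CC[C@@H](O[Si](C)(C)C(C)(C)C)CCl | intermediate
10 | tert-butyl{[(2R)-1-iodopent-4-en-2-yl]oxy}dimethylsilane | C=CC[C@@H](O[Si](C)(C)C(C)(C)C)CI | intermediate
11 | (3R)-3-(tert-butyldimethylsilyloxy)-8-methoxy-1-methylidene-6-phenyl-1,2,3,4-tetrahydronaphthalene | C=C1C[C@@H](O[Si](C)(C)C(C)(C)C)Cc2cc(-c3ccccc3)cc(OC)c12 | intermediate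
12 | spiro ozonide (1,2,4-trioxolane at C1) of 11, (3S) carbinol, spiro centre unassigned (formed and consumed in step 7) | C1OC2(OO1)C[C@@H](O[Si](C)(C)C(C)(C)C)Cc1cc(-c3ccccc3)cc(OC)c12 | intermediate
13 | (3S)-3-(tert-butyldimethylsilyloxy)-8-methoxy-6-phenyl-3,4-dihydronaphthalen-1(2H)-one | O=C1C[C@@H](O[Si](C)(C)C(C)(C)C)Cc2cc(-c3ccccc3)cc(OC)c12 | intermediate
14 | (3S)-5-bromo-3-(tert-butyldimethylsilyloxy)-8-methoxy-6-phenyl-3,4-dihydronaphthalen-1(2H)-one | O=C1C[C@@H](O[Si](C)(C)C(C)(C)C)Cc2c(Br)c(-c3ccccc3)cc(OC)c12 | intermediate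
15 | (3S)-3-(tert-butyldimethylsilyloxy)-8-methoxy-6-phenyl-5-(4,4,5,5-tetramethyl-1,3,2-dioxaborolan-2-yl)-3,4-dihydronaphthalen-1(2H)-one | O=C1C[C@@H](O[Si](C)(C)C(C)(C)C)Cc2c(B3OC(C)(C)C(C)(C)O3)c(-c3ccccc3)cc(OC)c12 | intermediate
16 | malonyl dichloride | O=C(Cl)CC(=O)Cl | starting material
17 | 6-chloro-4-hydroxy-2-oxo-2H-pyran-3-carbonyl chloride (formed and consumed in step 10) | O=C(Cl)c1c(O)cc(Cl)oc1=O | intermediate
18 | 6-chloro-4-hydroxy-2-oxo-2H-pyran-3-carboxylic acid (formed and consumed in step 10) | O=C(O)c1c(O)cc(Cl)oc1=O | intermediate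
19 | 6-chloro-4-hydroxy-2H-pyran-2-one | O=c1cc(O)cc(Cl)o1 | intermediate
20 | 4-(benzyloxy)-6-chloro-2H-pyran-2-one | O=c1cc(OCc2ccccc2)cc(Cl)o1 | intermediate
21 | (3S)-5-[4-(benzyloxy)-2-oxo-2H-pyran-6-yl]-3-(tert-butyldimethylsilyloxy)-8-methoxy-6-phenyl-3,4-dihydronaphthalen-1(2H)-one | O=C1C[C@@H](O[Si](C)(C)C(C)(C)C)Cc2c(-c3cc(OCc4ccccc4)cc(=O)o3)c(-c3ccccc3)cc(OC)c12 | intermediate
22 | (3S)-3-(tert-butyldimethylsilyloxy)-8-hydroxy-5-(4-hydroxy-2-oxo-2H-pyran-6-yl)-6-phenyl-3,4-dihydronaphthalen-1(2H)-one | O=C1C[C@@H](O[Si](C)(C)C(C)(C)C)Cc2c(-c3cc(O)cc(=O)o3)c(-c3ccccc3)cc(O)c12 | intermediate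
23 | wailupemycin F, (3S)-3,8-dihydroxy-5-(4-hydroxy-2-oxo-2H-pyran-6-yl)-6-phenyl-3,4-dihydronaphthalen-1(2H)-one | O=C1C[C@@H](O)Cc2c1c(O)cc(-c1ccccc1)c2-c1cc(O)cc(=O)o1 | target

Total step count: 14.
Longest linear sequence: 10 steps (steps 3, 4, 5, 6, 7, 8, 9, 12, 13, 14, from (R)-epichlorohydrin).

Steps most likely to fail

Step 6. The β-branched, β-oxygenated primary iodide may add too slowly to the palladacycle, so that the aryl–norbornyl palladium species is diverted into reduction or norbornene-containing by-products. The palladium hydride released at the end may also re-add and move the double bond into ring B, after which loss of silanol would aromatise that ring. The fallback sets out from 3 and 8 and returns at 11, making the two bonds one at a time by classical chemistry. Iodination of 3 with N-iodosuccinimide in MeCN goes ortho to the amino group, the para position being occupied, and gives 3-iodo-5-methoxybiphenyl-4-amine F1. Sandmeyer bromination (t-BuONO, CuBr2, MeCN) gives 4-bromo-3-iodo-5-methoxybiphenyl F2. Chlorohydrin 8 is closed with aqueous NaOH to (2R)-2-(prop-2-en-1-yl)oxirane F3. Selective iodine–magnesium exchange of F2 (i-PrMgCl·LiCl, THF, −40 °C) followed by CuI-catalysed opening of F3 at its terminal carbon forms C4–C4a and gives (2R)-1-(4-bromo-5-methoxybiphenyl-3-yl)pent-4-en-2-ol F4. Silylation (TBSCl, imidazole, DMF) gives {[(2R)-1-(4-bromo-5-methoxybiphenyl-3-yl)pent-4-en-2-yl]oxy}(tert-butyl)dimethylsilane F5. An ordinary intramolecular 6-exo Heck reaction (Pd(OAc)2, PPh3, K2CO3, MeCN, 80 °C) then forms C1–C8a and delivers 11.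

Step 12. Transmetalation at the doubly ortho-flanked C5 boronate may be slow, letting protodeboronation, hydrolytic opening of the chloropyranone or base-induced β-elimination of the silyloxy group (with aromatisation of ring B) overtake the coupling. The fallback sets out from 14 and returns at 22, building the pyranone on the arene instead of coupling it. Base-free Stille vinylation of 14 (tributyl(vinyl)stannane, Pd(PPh3)4, toluene, 100 °C) gives (3S)-3-(tert-butyldimethylsilyloxy)-5-ethenyl-8-methoxy-6-phenyl-3,4-dihydronaphthalen-1(2H)-one F6. Lemieux–Johnson cleavage (OsO4 cat., NaIO4, 2,6-lutidine, dioxane/H2O) gives (3S)-3-(tert-butyldimethylsilyloxy)-5-formyl-8-methoxy-6-phenyl-3,4-dihydronaphthalen-1(2H)-one F7. The dienol ether [(2,2-dimethyl-4-methylidene-4H-1,3-dioxin-6-yl)oxy]trimethylsilane F8 is made from 2,2,6-trimethyl-4H-1,3-dioxin-4-one (LiN(i-Pr)2, Me3SiCl, THF, −78 °C). It adds to the aldehyde of F7 in a vinylogous Mukaiyama aldol reaction (BF3·OEt2, CH2Cl2, −78 °C) to give (3S)-3-(tert-butyldimethylsilyloxy)-5-[2-(2,2-dimethyl-4-oxo-4H-1,3-dioxin-6-yl)-1-hydroxyethyl]-8-methoxy-6-phenyl-3,4-dihydronaphthalen-1(2H)-one F9, whose new carbinol centre is of no consequence. Dess–Martin oxidation gives (3S)-3-(tert-butyldimethylsilyloxy)-5-[(2,2-dimethyl-4-oxo-4H-1,3-dioxin-6-yl)acetyl]-8-methoxy-6-phenyl-3,4-dihydronaphthalen-1(2H)-one F10. Heating in toluene at 110 °C expels acetone, and the acylketene is trapped by the aryl ketone enol to give (3S)-3-(tert-butyldimethylsilyloxy)-5-(4-hydroxy-2-oxo-2H-pyran-6-yl)-8-methoxy-6-phenyl-3,4-dihydronaphthalen-1(2H)-one F11. BCl3 in CH2Cl2 at −78 °C then removes only the peri methyl ether and gives 22.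

Step 13. When the Lewis acid meets the fully assembled intermediate, the benzyl cation may be transferred to the electron-rich rings, the silyl ether may be stripped, and the C3 oxygen may be lost with aromatisation of ring B. The fallback sets out from 13 and returns at 22. It moves the boron reagent to the simple ketone, where one chelation-assisted cleavage is all that is asked, and ends with a neutral hydrogenolysis. BCl3 (CH2Cl2, −78 °C) on 13 gives (3S)-3-(tert-butyldimethylsilyloxy)-8-hydroxy-6-phenyl-3,4-dihydronaphthalen-1(2H)-one F12. NBS in MeCN brominates para to the phenol and gives (3S)-5-bromo-3-(tert-butyldimethylsilyloxy)-8-hydroxy-6-phenyl-3,4-dihydronaphthalen-1(2H)-one F13. Miyaura borylation (B2pin2, Pd2(dba)3, XPhos, KOAc, dioxane) gives (3S)-3-(tert-butyldimethylsilyloxy)-8-hydroxy-6-phenyl-5-(4,4,5,5-tetramethyl-1,3,2-dioxaborolan-2-yl)-3,4-dihydronaphthalen-1(2H)-one F14. Suzuki coupling with 20 (Pd(OAc)2, SPhos, K3PO4) gives (3S)-5-[4-(benzyloxy)-2-oxo-2H-pyran-6-yl]-3-(tert-butyldimethylsilyloxy)-8-hydroxy-6-phenyl-3,4-dihydronaphthalen-1(2H)-one F15. Hydrogenolysis (H2, Pd/C, EtOAc, rt) removes the benzyl group and gives 22.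

Further compounds

F1 | step 6 | 3-iodo-5-methoxybiphenyl-4-amine | COc1cc(-c2ccccc2)cc(I)c1N
F2 | step 6 | 4-bromo-3-iodo-5-methoxybiphenyl | COc1cc(-c2ccccc2)cc(I)c1Br
F3 | step 6 | (2R)-2-(prop-2-en-1-yl)oxirane | C=CC[C@@H]1CO1
F4 | step 6 | (2R)-1-(4-bromo-5-methoxybiphenyl-3-yl)pent-4-en-2-ol | C=CC[C@@H](O)Cc1cc(-c2ccccc2)cc(OC)c1Br
F5 | step 6 | {[(2R)-1-(4-bromo-5-methoxybiphenyl-3-yl)pent-4-en-2-yl]oxy}(tert-butyl)dimethylsilane | C=CC[C@@H](O[Si](C)(C)C(C)(C)C)Cc1cc(-c2ccccc2)cc(OC)c1Br
F6 | step 12 | (3S)-3-(tert-butyldimethylsilyloxy)-5-ethenyl-8-methoxy-6-phenyl-3,4-dihydronaphthalen-1(2H)-one | O=C1C[C@@H](O[Si](C)(C)C(C)(C)C)Cc2c(C=C)c(-c3ccccc3)cc(OC)c12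
F7 | step 12 | (3S)-3-(tert-butyldimethylsilyloxy)-5-formyl-8-methoxy-6-phenyl-3,4-dihydronaphthalen-1(2H)-one | O=C1C[C@@H](O[Si](C)(C)C(C)(C)C)Cc2c(C=O)c(-c3ccccc3)cc(OC)c12
F8 | step 12 | [(2,2-dimethyl-4-methylidene-4H-1,3-dioxin-6-yl)oxy]trimethylsilane | C=C1C=C(O[Si](C)(C)C)OC(C)(C)O1
F9 | step 12 | (3S)-3-(tert-butyldimethylsilyloxy)-5-[2-(2,2-dimethyl-4-oxo-4H-1,3-dioxin-6-yl)-1-hydroxyethyl]-8-methoxy-6-phenyl-3,4-dihydronaphthalen-1(2H)-one | O=C1C[C@@H](O[Si](C)(C)C(C)(C)C)Cc2c(C(O)CC3=CC(=O)OC(C)(C)O3)c(-c3ccccc3)cc(OC)c12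
F10 | step 12 | (3S)-3-(tert-butyldimethylsilyloxy)-5-[(2,2-dimethyl-4-oxo-4H-1,3-dioxin-6-yl)acetyl]-8-methoxy-6-phenyl-3,4-dihydronaphthalen-1(2H)-one | O=C1C[C@@H](O[Si](C)(C)C(C)(C)C)Cc2c(C(=O)CC3=CC(=O)OC(C)(C)O3)c(-c3ccccc3)cc(OC)c12
F11 | step 12 | (3S)-3-(tert-butyldimethylsilyloxy)-5-(4-hydroxy-2-oxo-2H-pyran-6-yl)-8-methoxy-6-phenyl-3,4-dihydronaphthalen-1(2H)-one | O=C1C[C@@H](O[Si](C)(C)C(C)(C)C)Cc2c(-c3cc(O)cc(=O)o3)c(-c3ccccc3)cc(OC)c12
F12 | step 13 | (3S)-3-(tert-butyldimethylsilyloxy)-8-hydroxy-6-phenyl-3,4-dihydronaphthalen-1(2H)-one | O=C1C[C@@H](O[Si](C)(C)C(C)(C)C)Cc2cc(-c3ccccc3)cc(O)c12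
F13 | step 13 | (3S)-5-bromo-3-(tert-butyldimethylsilyloxy)-8-hydroxy-6-phenyl-3,4-dihydronaphthalen-1(2H)-one | O=C1C[C@@H](O[Si](C)(C)C(C)(C)C)Cc2c(Br)c(-c3ccccc3)cc(O)c12
F14 | step 13 | (3S)-3-(tert-butyldimethylsilyloxy)-8-hydroxy-6-phenyl-5-(4,4,5,5-tetramethyl-1,3,2-dioxaborolan-2-yl)-3,4-dihydronaphthalen-1(2H)-one | O=C1C[C@@H](O[Si](C)(C)C(C)(C)C)Cc2c(B3OC(C)(C)C(C)(C)O3)c(-c3ccccc3)cc(O)c12
F15 | step 13 | (3S)-5-[4-(benzyloxy)-2-oxo-2H-pyran-6-yl]-3-(tert-butyldimethylsilyloxy)-8-hydroxy-6-phenyl-3,4-dihydronaphthalen-1(2H)-one | O=C1C[C@@H](O[Si](C)(C)C(C)(C)C)Cc2c(-c3cc(OCc4ccccc4)cc(=O)o3)c(-c3ccccc3)cc(O)c12
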